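## The problem

Compound 27 has no stereocentre and no fused ring. Four benzene rings hang on a fifth through three methylene groups and one ethylene bridge, so the difficulty is regiochemical. Ring A is numbered C1 (methoxyl), C2 (hydrogen), C3 (hydroxyl), C4 (4-hydroxybenzyl), C5 (bridge Ca–Cb to ring B) and C6 (4-hydroxybenzyl), and this numbering is used for all intermediates. Its three carbon substituents sit on the contiguous positions C4, C5 and C6, an order and a crowding that stepwise electrophilic substitution of an electron-rich ring would not deliver reliably. The two oxygens of ring A must be told apart (methyl ether at C1, free phenol at C3), and ring B must carry the bridge ortho and a benzyl group para to its own hydroxyl. No element of the target can direct another; the only stereocentre of the route (Ca while it bears an ester) is racemic and is erased. The five phenols, the phloroglucinol-like ring A (open to oxidants and to electrophiles at C2) and the 4-hydroxybenzyl–arene bonds on that ring (which can ionise in strong acid) argue for benzyl protection throughout and one mild hydrogenolytic release at the end. The feature that opens the key step is that the bridge on C5 and the benzyl on C6 are neighbours and the C1 methoxyl flanks C6: this is the pattern left when a 3-methoxyaryne spanning C5–C6 takes a carbon nucleophile at C5 and a carbon electrophile at C6. In the aryne precursor C1, C3 and C5 then all bear oxygen, so ring A can be drawn from a phloroglucinol monomethyl ether.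

## Retrosynthesis

**27 from 26.** No skeletal bond is cut. The C6 methylene is taken back to a diaryl ketone and the five phenols to benzyl ethers, giving 26. A single hydrogenation over Pd/C should both hydrogenolyse the electron-rich benzophenone to the methylene and remove all benzyl groups. Keeping one protecting group for every phenol makes the last step the only deprotection.

**26 from 23 through 24.** Ca of 26 is given an ester, which leads to acid 24 and methyl ester 23. The ester serves only to make Ca nucleophilic in the key step. It is removed by hydrolysis and Barton reductive decarboxylation, a radical method that does not need the carbanion stabilisation this hindered arylacetic acid lacks. The forward steps must tolerate a non-enolisable diaryl ketone and five benzyl ethers, which both do.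

**23 from 12 and 20 (key disconnection).** The C5–Ca bond and the C6–carbonyl bond are cut together. The aryl fragment becomes aryne 21, generated from silyl triflate 12, and the other fragment is the alpha-substituted beta-keto ester 20. Against stepwise ortho-functionalisation of a preformed ring A, this cut forms both crowded bonds in one operation with the orientation fixed by the C1 methoxyl, and it joins the two halves of the molecule convergently. The precursors are much simpler: 12 is a pentasubstituted benzene with one carbon substituent, and 20 is an ordinary keto ester. The forward reaction must add a tertiary enolate to the aryne carbon that lies beside the C4 benzyl group, then close the aryl anion on the ketone (transient cyclobutenoxide 22) and fragment.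

**20 from 19 and 17.** The Ca–Cb bond is cut to the aroylacetate 19 and benzylic bromide 17. Alkylation of a beta-keto ester is preferred to acylating a ring B propanoate, because it needs no separate three-carbon homologation of ring B. Keto ester 19 is one Claisen step from commercial ketone 18. Bromide 17 comes from alcohol 16 and aldehyde 15, and 15 from bisphenol 13 by ortho-formylation to 14 and benzylation. The para positions of 13 are blocked, so formylation can only go ortho, and the only selectivity issue is mono against double reaction on a commodity diphenol.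

**12 from 6 through 7 and 11.** The silyl and triflate groups are traced to an ortho-bromophenol by the silylation, halogen–lithium exchange, retro-Brook and triflation sequence. The bromine is introduced on the symmetric resorcinol 6, whose two open positions are equivalent, so only one monobromide (7) can form. Bromination after monobenzylation would instead have to choose between ortho and para to the free hydroxyl. In phenoxide 9 the retro-Brook shift has marked which oxygen becomes the triflate. The other oxygen emerges as the free phenol of 11 and is benzylated last. A route through aroylation of a phloroglucinol triether and Lewis-acid demethylation was set aside because the Lewis acid would also strip benzyl ethers.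

**6 from 1 and 3 through 2 and 5.** The C4–CH2 bond is cut to aryllithium 4 and 4-(benzyloxy)benzyl bromide 3. The two MOM ethers of 2 direct lithiation to the carbon between them, which is exactly the carbon para to the methoxyl, and they are removed from 5 with mild acid. The metalation is done before any benzyl ether or diarylmethane is in the substrate. The starting point 1 is commercial 5-methoxyresorcinol.

## Roads not taken

**Alternative 1:** The bridge and the ring B hydroxyl are cut together by treating them as a reduced 2-arylbenzofuran, A1.
- Forward key step: the terminal alkyne A2 (ring A with both benzyl arms and an ethynyl group on C5) and the ortho-iodophenol A3 of ring B couple under palladium–copper catalysis, forming Cb–C1'. The phenol oxygen then adds to the alkyne to form O–Ca. Hydrogenation of A1 would then have to saturate the furan double bond, cleave the benzylic O–Ca bond and remove the benzyl ethers.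
- Merits: a dependable convergent coupling, the ring B oxygen placed by construction, and an endgame of one reductive operation where the chosen plan spends three steps removing its ester and ketone.
- Weak points: A2 is already a fully substituted ring A with three contiguous carbon substituents, so the C4/C5/C6 problem is moved into the synthesis of A2 and not solved. The aryl group on the furan carbon of A1 is twisted by two ortho benzyl groups, so the C–O hydrogenolysis, which depends on benzylic activation, may stop after partial reduction.
- Comparison: this road is shorter after its key step, and that step is lower in risk than the aryne insertion. The chosen plan sets against this a key step that itself builds the crowded C5/C6 edge while attaching the whole bridge, starting from a ring A precursor (12) with only one carbon substituent.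

**Alternative 2:** All three aryl–methylene bonds of the 4-hydroxybenzyl groups are cut at the ketone oxidation level.
- Forward key step: tribromide A5 (the protected bibenzyl brominated at C4, C6 and C5'), 4-(benzyloxy)phenylboronic acid A6 and carbon monoxide A7 undergo a threefold carbonylative Suzuki coupling with a palladium–phosphine catalyst to give tris-ketone A4. Hydrogenation then reduces three ketones and removes the benzyl ethers.
- Merits: three rings are attached in one step from one cheap reagent. The bibenzyl core is simple, and its bromination sites are the ones the ring oxygens activate. No decarboxylation is needed. If it worked, it would be the shortest route and the most convergent.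
- Weak points: the two bromides on ring A are electron-rich and flanked on both sides, so oxidative addition is slow, and at each of three sites direct biaryl coupling competes with carbon monoxide insertion. One lapse at any site gives an inseparable relative of A4. Three hindered diaryl ketones must then all be reduced.
- Comparison: step economy favours this road. The chosen plan offers one carbonyl to reduce and a product whose constitution is fixed by the mechanism, not by the ratio of two competing catalytic cycles.

**Alternative 3:** Ring A is built from acyclic pieces.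
- Forward key step: irradiation of the alpha-diazo enone A9 gives, by Wolff shift, a vinylketene. This adds methoxyacetylene A10 and passes through cyclobutenone opening and six-electron closure to the phenol A8.
- Merits: every substituent of ring A is placed by the connectivity of A9 and A10, so the regiochemistry is unambiguous. The free C3 hydroxyl (from the ketene carbon) and the C1 methoxyl (from the alkyne) are differentiated automatically. Here this road is better than the chosen plan, which needs the bromination and retro-Brook sequence to tell the two oxygens apart.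
- Weak points: A9 is a trisubstituted enone carrying three large arms and a diazo group next to a benzylic carbon, so it needs a long linear synthesis with control of alkene geometry and a diazo transfer at a hindered ketone. A10 is volatile and unstable. A fully substituted vinylketene may dimerise or be trapped faster than it meets the alkyne.
- Comparison: the chosen plan offers short, convergent access to both partners of its key step from catalogue aromatics, and accepts a more hindered bond formation in return.

Key step: step 13

## Route

Step 1
Reactants: 1 5-methoxyresorcinol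
Product: 2 1-methoxy-3,5-bis(methoxymethoxy)benzene
Conditions: MOMCl, i-Pr2NEt, CH2Cl2, 0 °C to rt
Reagents that add atoms: chloromethyl methyl ether, COCCl
Why: O-alkylation of both phenols (MOM ether formation); the MOM groups are the directing groups of step 2 and leave under mild acid.

Step 2
Reactants: 2 1-methoxy-3,5-bis(methoxymethoxy)benzene; 3 4-(benzyloxy)benzyl bromide
Product: 5 2-[4-(benzyloxy)benzyl]-5-methoxy-1,3-bis(methoxymethoxy)benzene, via 4-methoxy-2,6-bis(methoxymethoxy)phenyllithium 4 (not isolated)
Conditions: n-BuLi, THF, 0 °C to rt; then 3, −78 °C to rt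
Reagents that add atoms: none
Why: Directed ortho-metalation: the carbon between the two MOM ethers is doubly chelated and should be lithiated in preference to the carbons flanked by one MOM ether and the methoxyl; SN2 benzylation of aryllithium 4 by the reactive 4-alkoxybenzyl bromide then forms the C4–CH2 bond.

Step 3
Reactants: 5 2-[4-(benzyloxy)benzyl]-5-methoxy-1,3-bis(methoxymethoxy)benzene
Product: 6 2-[4-(benzyloxy)benzyl]-5-methoxybenzene-1,3-diol
Conditions: HCl (cat.), MeOH, 40 °C
Reagents that add atoms: none
Why: Acid-catalysed acetal exchange (MOM cleavage) with methanol as the formaldehyde acceptor; the aryl benzyl ether and the diarylmethane should survive dilute acid at this temperature.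

Step 4
Reactants: 6 2-[4-(benzyloxy)benzyl]-5-methoxybenzene-1,3-diol
Product: 7 2-[4-(benzyloxy)benzyl]-4-bromo-5-methoxybenzene-1,3-diol
Conditions: NBS (1.0 equiv), CH2Cl2/THF, −78 °C
Reagents that add atoms: N-bromosuccinimide, O=C1CCC(=O)N1Br
Why: Electrophilic aromatic bromination; the two open positions of 6 are equivalent by symmetry, so only one monobromide can form, the first bromine deactivates the ring toward a second, and the pendant benzyloxyphenyl ring is far less activated.

Step 5
Reactants: 7 2-[4-(benzyloxy)benzyl]-4-bromo-5-methoxybenzene-1,3-diol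
Product: 11 2-[4-(benzyloxy)benzyl]-3-hydroxy-5-methoxy-6-(trimethylsilyl)phenyl trifluoromethanesulfonate, via bis(trimethylsilyl) ether 8 (not isolated), via lithium 2-silylphenoxide 9 (not isolated), via O-silylated aryl triflate 10 (not isolated)
Conditions: HMDS, THF, 65 °C, then evaporate; n-BuLi, THF, −100 to −78 °C; Tf2O, −100 to 0 °C; citric acid, MeOH, 0 °C
Reagents that add atoms: hexamethyldisilazane, C[Si](C)(C)N[Si](C)(C)C; trifluoromethanesulfonic anhydride, O=S(=O)(OS(=O)(=O)C(F)(F)F)C(F)(F)F
Why: O-silylation, bromine–lithium exchange and 1,3-retro-Brook (O to C) silyl shift give phenoxide 9, in which only the oxygen that neighboured bromine is anionic; Tf2O therefore triflates that oxygen alone and mild acid frees the other from its labile silyl ether (the standard route to 2-silylaryl triflates).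

Step 6
Reactants: 11 2-[4-(benzyloxy)benzyl]-3-hydroxy-5-methoxy-6-(trimethylsilyl)phenyl trifluoromethanesulfonate
Product: 12 3-(benzyloxy)-2-[4-(benzyloxy)benzyl]-5-methoxy-6-(trimethylsilyl)phenyl trifluoromethanesulfonate
Conditions: BnBr, K2CO3, acetone, rt
Reagents that add atoms: benzyl bromide, BrCc1ccccc1
Why: Williamson benzylation of the single free phenol under weak heterogeneous base, without fluoride or soluble alkoxide, conditions under which a silylaryl triflate is expected to persist.

Step 7
Reactants: 13 bis(4-hydroxyphenyl)methane
Product: 14 2-hydroxy-5-(4-hydroxybenzyl)benzaldehyde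
Conditions: MgCl2, Et3N, paraformaldehyde (limiting), MeCN, reflux
Reagents that add atoms: paraformaldehyde (as formaldehyde), C=O
Why: Magnesium-mediated ortho-formylation of phenols (Casnati–Skattebøl); the para positions are blocked so only ortho attack is possible, and with formaldehyde limiting the mono-aldehyde should be the main component of a statistical mixture from which cheap 13 is recovered.

Step 8
Reactants: 14 2-hydroxy-5-(4-hydroxybenzyl)benzaldehyde
Product: 15 2-(benzyloxy)-5-[4-(benzyloxy)benzyl]benzaldehyde
Conditions: BnBr (2.2 equiv), K2CO3, DMF, 60 °C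
Reagents that add atoms: benzyl bromide, BrCc1ccccc1
Why: Williamson ether synthesis on both phenols; heating overcomes the hydrogen bond of the salicylaldehyde hydroxyl.

Step 9
Reactants: 15 2-(benzyloxy)-5-[4-(benzyloxy)benzyl]benzaldehyde
Product: 16 {2-(benzyloxy)-5-[4-(benzyloxy)benzyl]phenyl}methanol
Conditions: NaBH4, THF/MeOH, 0 °C
Reagents that add atoms: none
Why: Borohydride reduction of an aryl aldehyde; no other reducible group is present.

Step 10
Reactants: 16 {2-(benzyloxy)-5-[4-(benzyloxy)benzyl]phenyl}methanol
Product: 17 1-(benzyloxy)-4-[4-(benzyloxy)benzyl]-2-(bromomethyl)benzene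
Conditions: PBr3, CH2Cl2, 0 °C
Reagents that add atoms: phosphorus tribromide, BrP(Br)Br
Why: Conversion of a benzylic alcohol into the bromide through its phosphite ester; the electron-rich bromide is used without prolonged storage.

Step 11
Reactants: 18 4'-(benzyloxy)acetophenone
Product: 19 methyl 3-[4-(benzyloxy)phenyl]-3-oxopropanoate
Conditions: NaH, dimethyl carbonate, THF, reflux; then aq. HCl
Reagents that add atoms: dimethyl carbonate, COC(=O)OC
Why: Crossed Claisen condensation (methoxycarbonylation of a methyl ketone enolate), driven by deprotonation of the beta-keto ester formed.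

Step 12
Reactants: 19 methyl 3-[4-(benzyloxy)phenyl]-3-oxopropanoate; 17 1-(benzyloxy)-4-[4-(benzyloxy)benzyl]-2-(bromomethyl)benzene
Product: 20 methyl 2-{2-(benzyloxy)-5-[4-(benzyloxy)benzyl]benzyl}-3-[4-(benzyloxy)phenyl]-3-oxopropanoate (racemic)
Conditions: K2CO3, acetone, reflux (19 in slight excess)
Reagents that add atoms: none
Why: C-alkylation of a beta-keto ester enolate by a benzylic bromide forms Ca–Cb; a slight excess of 19 limits double alkylation, and the new stereocentre is formed without control and is racemic.

Step 13
Reactants: 12 3-(benzyloxy)-2-[4-(benzyloxy)benzyl]-5-methoxy-6-(trimethylsilyl)phenyl trifluoromethanesulfonate; 20 methyl 2-{2-(benzyloxy)-5-[4-(benzyloxy)benzyl]benzyl}-3-[4-(benzyloxy)phenyl]-3-oxopropanoate (racemic)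
Product: 23 methyl 2-{2-[4-(benzyloxy)benzoyl]-5-(benzyloxy)-6-[4-(benzyloxy)benzyl]-3-methoxyphenyl}-3-{2-(benzyloxy)-5-[4-(benzyloxy)benzyl]phenyl}propanoate (racemic), via 3-methoxyaryne 21 (not isolated), via cesium benzocyclobutenoxide 22 (not isolated)
Conditions: CsF (3 equiv), MeCN, 80 °C (12 in slight excess)
Reagents that add atoms: none
Why: Fluoride attacks silicon of 12 and triflate leaves, unmasking aryne 21 across C5–C6. The cesium enolate of 20 adds through carbon at C5, because the inductively withdrawing C1 methoxyl distorts the aryne and stabilises the aryl anion developing at C6. That anion adds to the neighbouring aryl ketone in a 4-exo-trig anionic closure to give benzocyclobutenoxide 22; this four-membered ring is not retained, since retro-aldol fragmentation breaks the Ca–carbonyl bond, releases the strain and leaves an ester-stabilised benzylic anion that is protonated by 20 or the medium. The net result is formal insertion of the aryne into the alpha-carbon–ketone bond, forming C5–Ca and C6–C(=O) in one operation. The closest known reaction type is the acyl-alkylation of arynes by beta-keto esters under CsF in MeCN, which is established for alpha-substituted keto esters and for 3-methoxyarynes; the present case combines both with a further substituent at C4. Ca becomes a stereocentre on protonation under no control, so 23 is racemic, which does not matter because the centre is erased in step 15. The selectivity needed is regiochemical (carbon to C5, acyl to C6) and is secured by the methoxyl, while C- over O-arylation follows the behaviour of keto ester enolates in this medium.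

Step 14
Reactants: 23 methyl 2-{2-[4-(benzyloxy)benzoyl]-5-(benzyloxy)-6-[4-(benzyloxy)benzyl]-3-methoxyphenyl}-3-{2-(benzyloxy)-5-[4-(benzyloxy)benzyl]phenyl}propanoate (racemic)
Product: 24 2-{2-[4-(benzyloxy)benzoyl]-5-(benzyloxy)-6-[4-(benzyloxy)benzyl]-3-methoxyphenyl}-3-{2-(benzyloxy)-5-[4-(benzyloxy)benzyl]phenyl}propanoic acid (racemic)
Conditions: LiOH·H2O, THF/MeOH/H2O, 60 °C; then aq. HCl
Reagents that add atoms: lithium hydroxide, [Li+].[OH-]
Why: Saponification of a methyl ester; the diaryl ketone cannot enolise and the benzyl ethers are inert to hydroxide, and heating allows for the hindered environment of the ester.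

Step 15
Reactants: 24 2-{2-[4-(benzyloxy)benzoyl]-5-(benzyloxy)-6-[4-(benzyloxy)benzyl]-3-methoxyphenyl}-3-{2-(benzyloxy)-5-[4-(benzyloxy)benzyl]phenyl}propanoic acid (racemic)
Product: 26 [4-(benzyloxy)phenyl]{4-(benzyloxy)-3-[4-(benzyloxy)benzyl]-2-(2-{2-(benzyloxy)-5-[4-(benzyloxy)benzyl]phenyl}ethyl)-6-methoxyphenyl}methanone, via thiohydroxamate ester 25 (not isolated)
Conditions: N-hydroxypyridine-2-thione, DCC, DMAP (cat.), CH2Cl2, rt, dark; then t-BuSH, visible light (W lamp), rt
Reagents that add atoms: none
Why: Barton reductive decarboxylation: the O-acyl thiohydroxamate 25 fragments in a radical chain to CO2 and a secondary benzylic radical at Ca, which takes hydrogen from the thiol; the Ca stereocentre is removed here.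

Step 16
Reactants: 26 [4-(benzyloxy)phenyl]{4-(benzyloxy)-3-[4-(benzyloxy)benzyl]-2-(2-{2-(benzyloxy)-5-[4-(benzyloxy)benzyl]phenyl}ethyl)-6-methoxyphenyl}methanone
Product: 27 2,4-bis(4-hydroxybenzyl)-3-{2-[2-hydroxy-5-(4-hydroxybenzyl)phenyl]ethyl}-5-methoxyphenol (CNP0134121.0)
Conditions: H2 (3 atm), 10% Pd/C, EtOAc/MeOH, HCl (cat.), 25–40 °C
Reagents that add atoms: none
Why: Catalytic hydrogenolysis: the five benzyl ethers are cleaved, and the electron-rich diaryl ketone is reduced through its benzhydrol, whose doubly benzylic C–O bond is hydrogenolysed under acid catalysis, to the C6 methylene; the methyl ether and the diarylmethane bonds are stable.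

## Compound list

1 | 5-methoxyresorcinol | COc1cc(O)cc(O)c1 | starting material
2 | 1-methoxy-3,5-bis(methoxymethoxy)benzene | COCOc1cc(OC)cc(OCOC)c1 | intermediate
3 | 4-(benzyloxy)benzyl bromide | BrCc1ccc(OCc2ccccc2)cc1 | starting material
4 | 4-methoxy-2,6-bis(methoxymethoxy)phenyllithium | [Li]c1c(OCOC)cc(OC)cc1OCOC | intermediate
5 | 2-[4-(benzyloxy)benzyl]-5-methoxy-1,3-bis(methoxymethoxy)benzene | COCOc1cc(OC)cc(OCOC)c1Cc1ccc(OCc2ccccc2)cc1 | intermediate
6 | 2-[4-(benzyloxy)benzyl]-5-methoxybenzene-1,3-diol | COc1cc(O)c(Cc2ccc(OCc3ccccc3)cc2)c(O)c1 | intermediate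
7 | 2-[4-(benzyloxy)benzyl]-4-bromo-5-methoxybenzene-1,3-diol | COc1cc(O)c(Cc2ccc(OCc3ccccc3)cc2)c(O)c1Br | intermediate
8 | bis(trimethylsilyl) ether of 7 | COc1cc(O[Si](C)(C)C)c(Cc2ccc(OCc3ccccc3)cc2)c(O[Si](C)(C)C)c1Br | intermediate
9 | lithium 2-[4-(benzyloxy)benzyl]-5-methoxy-6-(trimethylsilyl)-3-[(trimethylsilyl)oxy]phenoxide | COc1cc(O[Si](C)(C)C)c(Cc2ccc(OCc3ccccc3)cc2)c(O[Li])c1[Si](C)(C)C | intermediate
10 | 2-[4-(benzyloxy)benzyl]-5-methoxy-6-(trimethylsilyl)-3-[(trimethylsilyl)oxy]phenyl trifluoromethanesulfonate | COc1cc(O[Si](C)(C)C)c(Cc2ccc(OCc3ccccc3)cc2)c(OS(=O)(=O)C(F)(F)F)c1[Si](C)(C)C | intermediate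
11 | 2-[4-(benzyloxy)benzyl]-3-hydroxy-5-methoxy-6-(trimethylsilyl)phenyl trifluoromethanesulfonate | COc1cc(O)c(Cc2ccc(OCc3ccccc3)cc2)c(OS(=O)(=O)C(F)(F)F)c1[Si](C)(C)C | intermediate
12 | 3-(benzyloxy)-2-[4-(benzyloxy)benzyl]-5-methoxy-6-(trimethylsilyl)phenyl trifluoromethanesulfonate | COc1cc(OCc2ccccc2)c(Cc2ccc(OCc3ccccc3)cc2)c(OS(=O)(=O)C(F)(F)F)c1[Si](C)(C)C | intermediate
13 | bis(4-hydroxyphenyl)methane | Oc1ccc(Cc2ccc(O)cc2)cc1 | starting material
14 | 2-hydroxy-5-(4-hydroxybenzyl)benzaldehyde | O=Cc1cc(Cc2ccc(O)cc2)ccc1O | intermediate
15 | 2-(benzyloxy)-5-[4-(benzyloxy)benzyl]benzaldehyde | O=Cc1cc(Cc2ccc(OCc3ccccc3)cc2)ccc1OCc1ccccc1 | intermediate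
16 | {2-(benzyloxy)-5-[4-(benzyloxy)benzyl]phenyl}methanol | OCc1cc(Cc2ccc(OCc3ccccc3)cc2)ccc1OCc1ccccc1 | intermediate
17 | 1-(benzyloxy)-4-[4-(benzyloxy)benzyl]-2-(bromomethyl)benzene | BrCc1cc(Cc2ccc(OCc3ccccc3)cc2)ccc1OCc1ccccc1 | intermediate
18 | 4'-(benzyloxy)acetophenone | CC(=O)c1ccc(OCc2ccccc2)cc1 | starting material
19 | methyl 3-[4-(benzyloxy)phenyl]-3-oxopropanoate | COC(=O)CC(=O)c1ccc(OCc2ccccc2)cc1 | intermediate
20 | methyl 2-{2-(benzyloxy)-5-[4-(benzyloxy)benzyl]benzyl}-3-[4-(benzyloxy)phenyl]-3-oxopropanoate (racemic) | COC(=O)C(Cc1cc(Cc2ccc(OCc3ccccc3)cc2)ccc1OCc1ccccc1)C(=O)c1ccc(OCc2ccccc2)cc1 | intermediate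
21 | 5-(benzyloxy)-6-[4-(benzyloxy)benzyl]-1,2-didehydro-3-methoxybenzene (aryne across C5–C6 of ring A) | COC1=CC(OCc2ccccc2)=C(Cc2ccc(OCc3ccccc3)cc2)C#C1 | intermediate
22 | cesium benzocyclobutenoxide from addition of the enolate of 20 to 21 and closure on the ketone (racemic, mixture of diastereomers) | COC(=O)C1(Cc2cc(Cc3ccc(OCc4ccccc4)cc3)ccc2OCc2ccccc2)c2c(Cc3ccc(OCc4ccccc4)cc3)c(OCc3ccccc3)cc(OC)c2C1([O-])c1ccc(OCc2ccccc2)cc1.[Cs+] | intermediate
23 | methyl 2-{2-[4-(benzyloxy)benzoyl]-5-(benzyloxy)-6-[4-(benzyloxy)benzyl]-3-methoxyphenyl}-3-{2-(benzyloxy)-5-[4-(benzyloxy)benzyl]phenyl}propanoate (racemic) | COc1cc(OCc2ccccc2)c(Cc2ccc(OCc3ccccc3)cc2)c(C(Cc2cc(Cc3ccc(OCc4ccccc4)cc3)ccc2OCc2ccccc2)C(=O)OC)c1C(=O)c1ccc(OCc2ccccc2)cc1 | intermediate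
24 | 2-{2-[4-(benzyloxy)benzoyl]-5-(benzyloxy)-6-[4-(benzyloxy)benzyl]-3-methoxyphenyl}-3-{2-(benzyloxy)-5-[4-(benzyloxy)benzyl]phenyl}propanoic acid (racemic) | COc1cc(OCc2ccccc2)c(Cc2ccc(OCc3ccccc3)cc2)c(C(Cc2cc(Cc3ccc(OCc4ccccc4)cc3)ccc2OCc2ccccc2)C(=O)O)c1C(=O)c1ccc(OCc2ccccc2)cc1 | intermediate
25 | 2-thioxopyridin-1(2H)-yl ester of acid 24 (racemic) | COc1cc(OCc2ccccc2)c(Cc2ccc(OCc3ccccc3)cc2)c(C(Cc2cc(Cc3ccc(OCc4ccccc4)cc3)ccc2OCc2ccccc2)C(=O)On2ccccc2=S)c1C(=O)c1ccc(OCc2ccccc2)cc1 | intermediate
26 | [4-(benzyloxy)phenyl]{4-(benzyloxy)-3-[4-(benzyloxy)benzyl]-2-(2-{2-(benzyloxy)-5-[4-(benzyloxy)benzyl]phenyl}ethyl)-6-methoxyphenyl}methanone | COc1cc(OCc2ccccc2)c(Cc2ccc(OCc3ccccc3)cc2)c(CCc2cc(Cc3ccc(OCc4ccccc4)cc3)ccc2OCc2ccccc2)c1C(=O)c1ccc(OCc2ccccc2)cc1 | intermediate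
27 | 2,4-bis(4-hydroxybenzyl)-3-{2-[2-hydroxy-5-(4-hydroxybenzyl)phenyl]ethyl}-5-methoxyphenol (CNP0134121.0) | COc1cc(O)c(Cc2ccc(O)cc2)c(CCc2cc(Cc3ccc(O)cc3)ccc2O)c1Cc1ccc(O)cc1 | target

## Step count and risks

Total: 16 steps. Longest linear sequence: 10 steps (steps 1–6, then 13–16).

**Step 13 (key step).** The tertiary enolate of 20 may add too slowly to the aryne carbon flanked by the C4 benzyl group. Aryne decomposition, attack at C6 against the methoxyl's bias, protonation of the C6 anion before it closes on the ketone (plain alpha-arylation) or O-arylation could then take over. Fallback: set out from 12 and the unbranched keto ester 19 under the same fluoride conditions, where the secondary enolate is the standard case of the reaction. This should give methyl {2-[4-(benzyloxy)benzoyl]-5-(benzyloxy)-6-[4-(benzyloxy)benzyl]-3-methoxyphenyl}acetate F1. The same two bonds are still formed by insertion. The only acidic position of F1 is the arylacetate methylene, so deprotonation with LiHMDS in THF at −78 °C and alkylation with bromide 17 would form Ca–Cb afterwards and return to the route at 23.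

**Step 2.** Halogen–lithium exchange between aryllithium 4 and the electron-rich benzylic bromide could lead to homocoupling and reprotonated arene, and some metalation could occur beside the methoxyl. Fallback: set out from 2, generate 4 as before and add it to commercial 4-(benzyloxy)benzaldehyde, a carbonyl addition with no exchange pathway, to give [4-(benzyloxy)phenyl][4-methoxy-2,6-bis(methoxymethoxy)phenyl]methanol F2. Ionic deoxygenation of this highly stabilised benzhydrol with Et3SiH and a few equivalents of TFA in CH2Cl2 at −40 °C returns to the route at 5.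

**Step 5 (and the benzylation of step 6).** n-BuLi could attack the second silyl ether, the silyl shift to the crowded carbon could be incomplete, or the silyl group could be lost during hydrolysis or the later base treatment. Fallback: set out from 6 and differentiate the oxygens first.
- Monobenzylation with one equivalent of BnBr and K2CO3 (statistical, diol recovered) gives 3-(benzyloxy)-2-[4-(benzyloxy)benzyl]-5-methoxyphenol F3.
- Amine-catalysed ortho-bromination (NBS, cat. i-Pr2NH, CH2Cl2) gives 3-(benzyloxy)-2-[4-(benzyloxy)benzyl]-6-bromo-5-methoxyphenol F4.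
- HMDS gives its trimethylsilyl ether F5; n-BuLi then gives lithium 3-(benzyloxy)-2-[4-(benzyloxy)benzyl]-5-methoxy-6-(trimethylsilyl)phenoxide F6 by retro-Brook shift.
- Tf2O converts F6 into the triflate, returning to the route at 12 with no free phenol ever present beside the silyl triflate.

**Step 15.** Acylation of the thiohydroxamic acid by the hindered keto acid may fail (ring closure of the acid onto the ortho ketone competes), or light absorbed by the diaryl ketone may cause side reactions. Fallback: set out from 24 and make the isolable redox-active ester with N-hydroxyphthalimide and N,N'-diisopropylcarbodiimide, the N-(acyloxy)phthalimide F7. Reductive fragmentation by single-electron transfer (Ru(bpy)3Cl2, Hantzsch ester, i-Pr2NEt, blue light) avoids the thiyl chain and returns to the route at 26.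

**Step 16.** The twisted diaryl ketone may adsorb poorly on the catalyst, so reduction could stall at the ketone or benzhydrol while the benzyl ethers are cleaved. Fallback: set out from 26 and reduce the carbonyl first in solution by ionic hydrogenation (Et3SiH, TFA, CH2Cl2, 0 °C) to the pentabenzyl ether of the target, F8. Neutral hydrogenolysis over Pd/C then returns to the route at 27.

## Further compounds

F1 | step 13 | methyl {2-[4-(benzyloxy)benzoyl]-5-(benzyloxy)-6-[4-(benzyloxy)benzyl]-3-methoxyphenyl}acetate | COC(=O)Cc1c(Cc2ccc(OCc3ccccc3)cc2)c(OCc2ccccc2)cc(OC)c1C(=O)c1ccc(OCc2ccccc2)cc1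
F2 | step 2 | [4-(benzyloxy)phenyl][4-methoxy-2,6-bis(methoxymethoxy)phenyl]methanol (racemic) | COCOc1cc(OC)cc(OCOC)c1C(O)c1ccc(OCc2ccccc2)cc1
F3 | step 5 | 3-(benzyloxy)-2-[4-(benzyloxy)benzyl]-5-methoxyphenol | COc1cc(O)c(Cc2ccc(OCc3ccccc3)cc2)c(OCc2ccccc2)c1
F4 | step 5 | 3-(benzyloxy)-2-[4-(benzyloxy)benzyl]-6-bromo-5-methoxyphenol | COc1cc(OCc2ccccc2)c(Cc2ccc(OCc3ccccc3)cc2)c(O)c1Br
F5 | step 5 | trimethylsilyl ether of F4 | COc1cc(OCc2ccccc2)c(Cc2ccc(OCc3ccccc3)cc2)c(O[Si](C)(C)C)c1Br
F6 | step 5 | lithium 3-(benzyloxy)-2-[4-(benzyloxy)benzyl]-5-methoxy-6-(trimethylsilyl)phenoxide | COc1cc(OCc2ccccc2)c(Cc2ccc(OCc3ccccc3)cc2)c(O[Li])c1[Si](C)(C)C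
F7 | step 15 | 1,3-dioxoisoindolin-2-yl ester of acid 24 (racemic) | COc1cc(OCc2ccccc2)c(Cc2ccc(OCc3ccccc3)cc2)c(C(Cc2cc(Cc3ccc(OCc4ccccc4)cc3)ccc2OCc2ccccc2)C(=O)ON2C(=O)c3ccccc3C2=O)c1C(=O)c1ccc(OCc2ccccc2)cc1
F8 | step 16 | pentabenzyl ether of 27: 1-(benzyloxy)-2,4-bis[4-(benzyloxy)benzyl]-3-(2-{2-(benzyloxy)-5-[4-(benzyloxy)benzyl]phenyl}ethyl)-5-methoxybenzene | COc1cc(OCc2ccccc2)c(Cc2ccc(OCc3ccccc3)cc2)c(CCc2cc(Cc3ccc(OCc4ccccc4)cc3)ccc2OCc2ccccc2)c1Cc1ccc(OCc2ccccc2)cc1
A1 | alternative 1 | 2-{3-(benzyloxy)-2,6-bis[4-(benzyloxy)benzyl]-5-methoxyphenyl}-5-[4-(benzyloxy)benzyl]benzofuran | COc1cc(OCc2ccccc2)c(Cc2ccc(OCc3ccccc3)cc2)c(-c2cc3cc(Cc4ccc(OCc5ccccc5)cc4)ccc3o2)c1Cc1ccc(OCc2ccccc2)cc1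
A2 | alternative 1 | 1-(benzyloxy)-2,4-bis[4-(benzyloxy)benzyl]-3-ethynyl-5-methoxybenzene | COc1cc(OCc2ccccc2)c(Cc2ccc(OCc3ccccc3)cc2)c(C#C)c1Cc1ccc(OCc2ccccc2)cc1
A3 | alternative 1 | 4-[4-(benzyloxy)benzyl]-2-iodophenol | Oc1ccc(Cc2ccc(OCc3ccccc3)cc2)cc1I
A4 | alternative 2 | tris(diaryl ketone) analogue of the pentabenzyl-protected target | COc1cc(OCc2ccccc2)c(C(=O)c2ccc(OCc3ccccc3)cc2)c(CCc2cc(C(=O)c3ccc(OCc4ccccc4)cc3)ccc2OCc2ccccc2)c1C(=O)c1ccc(OCc2ccccc2)cc1
A5 | alternative 2 | 1-(benzyloxy)-3-{2-[2-(benzyloxy)-5-bromophenyl]ethyl}-2,4-dibromo-5-methoxybenzene | COc1cc(OCc2ccccc2)c(Br)c(CCc2cc(Br)ccc2OCc2ccccc2)c1Br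
A6 | alternative 2 | 4-(benzyloxy)phenylboronic acid | OB(O)c1ccc(OCc2ccccc2)cc1
A7 | alternative 2 | carbon monoxide | [C-]#[O+]
A8 | alternative 3 | target with the ring A hydroxyl free and the four other phenols as benzyl ethers | COc1cc(O)c(Cc2ccc(OCc3ccccc3)cc2)c(CCc2cc(Cc3ccc(OCc4ccccc4)cc3)ccc2OCc2ccccc2)c1Cc1ccc(OCc2ccccc2)cc1
A9 | alternative 3 | (4E)-4-(2-{2-(benzyloxy)-5-[4-(benzyloxy)benzyl]phenyl}ethyl)-1,6-bis[4-(benzyloxy)phenyl]-2-diazohex-4-en-3-one | [N-]=[N+]=C(Cc1ccc(OCc2ccccc2)cc1)C(=O)/C(CCc1cc(Cc2ccc(OCc3ccccc3)cc2)ccc1OCc1ccccc1)=C/Cc1ccc(OCc2ccccc2)cc1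
A10 | alternative 3 | methoxyacetylene | COC#C
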